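**Plan**

1. Cuts: the C15–O ester bond; the C2 carbinol back to a C2 ketone; then, in one retro-step, the C9–C10 bond of ring B and the C1 bridge of ring A, which reconnects C2 to C10 as a 1-hydroxybicyclo[3.1.0]hexane; then C6–C7 (sulfone alkylation) and C5–C6 (conjugate addition to 2,4,4-trimethylcyclopent-2-enone).
2. Enabling feature: ring A is a cyclohexanone whose carbonyl carbon C2 is 1,3 to the quaternary C10, and C10 carries C9 of ring B. O-radical scission of the internal C2–C10 bond of the bicyclohexanol (cyclopentane C2–C3–C4–C5–C10, cyclopropane carbon C1) gives the six-membered ketone and a tertiary C10 radical placed to close ring B on C9.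
3. Forward: cyclopentenone → C5 side chain with regiodefined silyl enol ether → cyclopropane (C1) → union with the citronellol-derived (E)-allyl sulfone → ring A (five to six) and ring B (6-endo) in one step, the C7 sulfonyl group leaving to place C7=C8 → ketone reduction → esterification.
4. Stereochemistry: C13 from (R)-citronellol; C5 from the sulfur stereocentre of an allyl sulfoxide; C10 and C9 relayed from C5 and the E alkene through a chair transition state; C2 by thermodynamic reduction.
5. Helpers removed on the way: p-tolylsulfinyl auxiliary (step 7), silyl groups (step 9), cyclopropane and phenylsulfonyl group (step 10).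

Key step: step 10

Numbering: labdane numbering is used throughout (ring A = C1–C5, C10; ring B = C5–C10; side chain C11–C15; methyls C16 on C13, C17 on C8, C18/C19 on C4, C20 on C10).

Assumption: the sense of induction in step 5 is taken from the lithium-chelated, chair-like ten-membered transition state (aryl group outside), which for the (S)-sulfoxide puts the new bond on the face giving the (S)-configured ring carbon (C5); if the opposite sense held, the enantiomeric sulfinate would be used in step 4 and nothing else changes.

**Route**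

Step 1
Reactants: 1 (R)-citronellol
Product: 2 (R)-citronellyl tert-butyldimethylsilyl ether
Conditions: TBSCl, imidazole, DMF, 25 °C
Reagents that add atoms: tert-butyldimethylsilyl chloride, CC(C)(C)[Si](C)(C)Cl
Why: Standard silylation of the primary alcohol; the C13 stereocentre comes unchanged from the chiral pool.

Step 2
Reactants: 2 (R)-citronellyl tert-butyldimethylsilyl ether
Product: 3 (2E,6R)-8-(tert-butyldimethylsilyloxy)-2,6-dimethyloct-2-en-1-ol
Conditions: SeO2 (0.1 equiv), t-BuOOH, salicylic acid (cat.), CH2Cl2, 25 °C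
Reagents that add atoms: tert-butyl hydroperoxide, CC(C)(C)OO
Why: Riley allylic oxidation (ene reaction then [2,3] shift) attacks the methyl group trans to the chain, so the E geometry of the later C8=C9 alkene is fixed here; the new CH2OH carbon is C7.

Step 3
Reactants: 3 (2E,6R)-8-(tert-butyldimethylsilyloxy)-2,6-dimethyloct-2-en-1-ol
Product: 5 (E)-allyl phenyl sulfone of the chain, via allylic mesylate 4 (not isolated)
Conditions: MsCl, Et3N, CH2Cl2, −40 °C; then PhSO2Na, DMF, 25 °C
Reagents that add atoms: sodium benzenesulfinate, [Na+].[O-]S(=O)c1ccccc1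
Why: SN2 S-alkylation of the sulfinate at the primary allylic carbon; the alkene geometry is not touched.

Step 4
Reactants: 6 (1S,2R,5S)-(+)-menthyl (R)-p-toluenesulfinate; 7 allylmagnesium bromide
Product: 8 (S)-allyl p-tolyl sulfoxide
Conditions: Et2O–toluene, −78 → 0 °C; cold work-up, used at once
Reagents that add atoms: none
Why: Andersen sulfoxide synthesis with inversion at sulfur; the product is kept cold because allyl sulfoxides racemise by [2,3] shift.

Step 5
Reactants: 8 (S)-allyl p-tolyl sulfoxide; 9 2,4,4-trimethylcyclopent-2-en-1-one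
Product: 12 (3S)-triethylsilyl enol ether carrying the (E)-3-(p-tolylsulfinyl)allyl group at C5, via lithiated allyl sulfoxide 10 (not isolated), via lithium enolate 11 (not isolated)
Conditions: LDA, THF, −78 °C; 9, −78 °C; then TESCl, Et3N, HMPA, −78 → −30 °C
Reagents that add atoms: chlorotriethylsilane, CC[Si](Cl)(CC)CC
Why: Kinetic 1,4-γ conjugate addition of a sulfinyl-allyl anion, a reaction type known for 2-methylcyclopent-2-enone with enolate capture; the sulfur stereocentre sets C5 through the chelated chair-like transition state, and silylation fixes the enolate as the tetrasubstituted C2=C10 enol ether.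

Step 6
Reactants: 12 triethylsilyl enol ether
Product: 13 1-(triethylsilyloxy)bicyclo[3.1.0]hexane with the vinyl sulfoxide side chain
Conditions: Et2Zn, CH2I2 (1:1, excess), CH2Cl2, 0 °C
Reagents that add atoms: diiodomethane, ICI
Why: Simmons–Smith (Furukawa) cyclopropanation of the electron-rich enol ether, the electron-poor vinyl sulfoxide being inert; the carbenoid should come anti to the C5 side chain, but the two new centres (C2, C10) are erased in step 10.

Step 7
Reactants: 13 cyclopropyl silyl ether with vinyl sulfoxide
Product: 15 [(4S)-3,3,5-trimethyl-1-(triethylsilyloxy)bicyclo[3.1.0]hexan-4-yl]methanol, via allyl sulfoxide 14 (not isolated)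
Conditions: DBU (0.3 equiv), CH2Cl2, 25 °C; AcOH; then O3, CH2Cl2–MeOH, −78 °C; NaBH4, −78 → 0 °C
Reagents that add atoms: ozone, [O-][O+]=O
Why: Base-mediated prototropic shift of the vinyl sulfoxide to the thermodynamically preferred γ-substituted allyl sulfoxide moves the alkene to C6=C7; ozonolysis with borohydride work-up then leaves a one-carbon CH2OH on C5, the aldehyde being reduced before C5 can epimerise.

Step 8
Reactants: 15 bicyclic primary alcohol; 5 chain allyl sulfone
Product: 18 coupled allyl sulfone (C7 epimers), via triflate 16 (not isolated), via lithiated sulfone 17 (not isolated)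
Conditions: 15, Tf2O, 2,6-lutidine, CH2Cl2, −78 °C; 5, n-BuLi, THF–HMPA, −78 °C; combine, −78 → −30 °C
Reagents that add atoms: none
Why: α-Alkylation of a lithiated allyl sulfone (α-selective) forms C6–C7; a triflate is used because the electrophilic carbon is β-branched; the C7 configuration is irrelevant because C7 becomes sp2.

Step 9
Reactants: 18 coupled allyl sulfone
Product: 19 cyclopropanol diol
Conditions: TBAF, AcOH, THF, 0 → 25 °C
Reagents that add atoms: none
Why: Fluoride desilylation of both silyl ethers, buffered so that neither base-induced opening of the cyclopropanol nor allyl-to-vinyl sulfone isomerisation occurs.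

Step 10
Reactants: 19 cyclopropanol diol
Product: 22 (13R)-15-hydroxylabd-7-en-2-one, via C10 radical 20 (not isolated), via C8 radical 21 (not isolated)
Conditions: Mn(acac)3 (0.2 equiv), degassed MeOH–MeCN, 0.01 M, 25 → 50 °C, Ar
Reagents that add atoms: none
Why: Proposed new method: the trivalent manganese alkoxide of 19 undergoes electron transfer with β-scission of the internal C2–C10 cyclopropane bond, turning the cyclopentane into the six-membered C2 ketone of ring A with a tertiary radical at C10 (20); this adds 6-endo-trig to C9 of the (E)-allyl sulfone, and the C8 radical 21 ejects PhSO2•, which places the alkene at C7=C8 and, on reduction by divalent manganese, regenerates the trivalent catalyst (net loss of PhSO2H, redox-neutral). The closest known reaction types are the manganese- and iron-mediated ring expansion of bicyclo[n.1.0]alkan-1-ols with 5-exo or intermolecular radical capture, the 6-endo steps of manganese-mediated polyene radical cyclisations, and radical allylation with allyl sulfones (SH2′). Ring A is not closed but enlarged from five to six atoms by insertion of C1, and ring B closes by 6-endo-trig attack of C10 on C9. C10 is set from C5 through a chair transition state with the C5–C6 tether equatorial (trans fusion, C20 axial), and C9 by the E geometry of C8=C9 in the same chair (side chain equatorial, H-9 anti to C20). The step needs internal rather than external bond scission (tertiary versus primary radical), 6-endo rather than 5-exo closure (attack at the less substituted alkene carbon avoids adjacent quaternary centres) and a single alkene position (given by the C7 sulfonyl leaving group, whose fast loss should also outrun hydrogen shifts that could reach C13).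

Step 11
Reactants: 22 (13R)-15-hydroxylabd-7-en-2-one
Product: 23 (13R)-labd-7-ene-2α,15-diol
Conditions: Li, NH3 (l)–THF, EtOH, −78 → −33 °C; then NH4Cl
Reagents that add atoms: none
Why: Dissolving-metal ketone reduction gives the thermodynamically preferred equatorial 2α-alcohol, whereas hydride reagents would approach from the equatorial side (axial face blocked by the syn-axial C19 and C20 methyls) and give the 2β-alcohol; the isolated trisubstituted alkene is inert.

Step 12
Reactants: 23 (13R)-labd-7-ene-2α,15-diol; 24 (E)-ferulic acid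
Product: 25 (13R)-2α-hydroxylabd-7-en-15-yl (E)-ferulate (target)
Conditions: PPh3, DIAD, THF, 0 → 25 °C
Reagents that add atoms: none
Why: Mitsunobu esterification activates the primary C15 alcohol selectively (backside attack at C2 is blocked by the syn-axial methyls), and the carboxylic acid, far more acidic than the phenol, acts as the nucleophile, so neither hydroxyl needs protection.

**Compound list**

1 | (R)-citronellol, (3R)-3,7-dimethyloct-6-en-1-ol | OCC[C@H](C)CCC=C(C)C | starting material
2 | tert-butyl{[(3R)-3,7-dimethyloct-6-en-1-yl]oxy}dimethylsilane | CC(C)(C)[Si](C)(C)OCC[C@H](C)CCC=C(C)C | intermediate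
3 | (2E,6R)-8-(tert-butyldimethylsilyloxy)-2,6-dimethyloct-2-en-1-ol | CC(C)(C)[Si](C)(C)OCC[C@H](C)CC/C=C(\C)CO | intermediate
4 | methanesulfonate of 3 | CC(C)(C)[Si](C)(C)OCC[C@H](C)CC/C=C(\C)COS(C)(=O)=O | intermediate
5 | tert-butyl{[(3R,6E)-3,7-dimethyl-8-(phenylsulfonyl)oct-6-en-1-yl]oxy}dimethylsilane | CC(C)(C)[Si](C)(C)OCC[C@H](C)CC/C=C(\C)CS(=O)(=O)c1ccccc1 | intermediate
6 | (1S,2R,5S)-(+)-menthyl (R)-p-toluenesulfinate | C[C@H]1CC[C@@H]([C@H](C1)O[S@@](=O)c1ccc(C)cc1)C(C)C | starting material
7 | allylmagnesium bromide | C=CC[Mg]Br | starting material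
8 | (S)-allyl p-tolyl sulfoxide | C=CC[S@](=O)c1ccc(C)cc1 | intermediate
9 | 2,4,4-trimethylcyclopent-2-en-1-one | CC1=CC(C)(C)CC1=O | starting material
10 | α-lithio derivative of 8 | [Li+].C=C[CH-][S@](=O)c1ccc(C)cc1 | intermediate
11 | lithium enolate of the 1,4-γ adduct | [Li+].[O-]C1=C(C)[C@@H](C/C=C/[S@](=O)c2ccc(C)cc2)C(C)(C)C1 | intermediate
12 | triethyl({(3S)-2,4,4-trimethyl-3-[(2E)-3-((S)-p-tolylsulfinyl)prop-2-en-1-yl]cyclopent-1-en-1-yl}oxy)silane | CC[Si](CC)(CC)OC1=C(C)[C@@H](C/C=C/[S@](=O)c2ccc(C)cc2)C(C)(C)C1 | intermediate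
13 | (4S)-3,3,5-trimethyl-4-[(2E)-3-((S)-p-tolylsulfinyl)prop-2-en-1-yl]-1-(triethylsilyloxy)bicyclo[3.1.0]hexane, cyclopropane CH2 anti to the C4 side chain | Cc1ccc(cc1)[S@@](=O)/C=C/C[C@H]1C(C)(C)C[C@]2(O[Si](CC)(CC)CC)C[C@]12C | intermediate
14 | (4S)-3,3,5-trimethyl-4-[(1E)-3-((S)-p-tolylsulfinyl)prop-1-en-1-yl]-1-(triethylsilyloxy)bicyclo[3.1.0]hexane | Cc1ccc(cc1)[S@@](=O)C/C=C/[C@H]1C(C)(C)C[C@]2(O[Si](CC)(CC)CC)C[C@]12C | intermediate
15 | [(4S)-3,3,5-trimethyl-1-(triethylsilyloxy)bicyclo[3.1.0]hexan-4-yl]methanol, cyclopropane CH2 anti to CH2OH | OC[C@H]1C(C)(C)C[C@]2(O[Si](CC)(CC)CC)C[C@]12C | intermediate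
16 | trifluoromethanesulfonate of 15 | FC(F)(F)S(=O)(=O)OC[C@H]1C(C)(C)C[C@]2(O[Si](CC)(CC)CC)C[C@]12C | intermediate
17 | α-lithio derivative of 5 | [Li+].CC(C)(C)[Si](C)(C)OCC[C@H](C)CC/C=C(\C)[CH-]S(=O)(=O)c1ccccc1 | intermediate
18 | coupled allyl sulfone: C7-phenylsulfonyl, (8E)-alkene, 15-OTBS chain on the silylated bicyclohexanol (C7 epimers) | CC(C)(C)[Si](C)(C)OCC[C@H](C)CC/C=C(\C)C(S(=O)(=O)c1ccccc1)C[C@H]1C(C)(C)C[C@]2(O[Si](CC)(CC)CC)C[C@]12C | intermediate
19 | cyclopropanol diol: 18 without both silyl groups | OCC[C@H](C)CC/C=C(\C)C(S(=O)(=O)c1ccccc1)C[C@H]1C(C)(C)C[C@]2(O)C[C@]12C | intermediate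
20 | ring-expanded tertiary C10 radical (3-oxocyclohexyl radical) | OCC[C@H](C)CC/C=C(\C)C(S(=O)(=O)c1ccccc1)C[C@H]1C(C)(C)CC(=O)C[C]1C | intermediate
21 | cyclised C8 radical, β to the C7 sulfonyl group | OCC[C@H](C)CC[C@H]1[C](C)C(S(=O)(=O)c2ccccc2)C[C@H]2C(C)(C)CC(=O)C[C@]12C | intermediate
22 | (13R)-15-hydroxylabd-7-en-2-one | OCC[C@H](C)CC[C@H]1C(C)=CC[C@H]2C(C)(C)CC(=O)C[C@]12C | intermediate
23 | (13R)-labd-7-ene-2α,15-diol | OCC[C@H](C)CC[C@H]1C(C)=CC[C@H]2C(C)(C)C[C@H](O)C[C@]12C | intermediate
24 | (E)-ferulic acid | COc1cc(/C=C/C(=O)O)ccc1O | starting material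
25 | (13R)-2α-hydroxylabd-7-en-15-yl (E)-ferulate | COc1cc(/C=C/C(=O)OCC[C@H](C)CC[C@H]2C(C)=CC[C@H]3C(C)(C)C[C@H](O)C[C@]23C)ccc1O | target

**Step count and risks**

Total steps: 12. Longest linear sequence: 9 (steps 4 to 12, from 6 and 9).

Steps most likely to fail:

1. Step 10 (proposed new method). The tertiary C10 radical may be quenched or oxidised before it closes ring B, the expelled sulfonyl radical may isomerise the allyl sulfone by addition–elimination, or the chair preference may be too weak. Fallback with known reactions, ring A still made by ring expansion: setting out from 19, FeCl3 in DMF at 0 °C cleaves the same internal cyclopropane bond with chlorine transfer to give the ring-expanded β-chloro ketone F1. NaOAc in hot MeOH eliminates HCl to the 4-substituted 3,5,5-trimethylcyclohex-2-enone F2. t-BuOK in t-BuOH–THF then closes ring B by intramolecular Michael addition of the allyl sulfone anion through its γ-carbon C9 onto C10 (α-attack would give a four-membered ring), giving under equilibrating conditions the 7-phenylsulfonyl labdenone F3. Li in NH3 with EtOH, as in step 11, removes the vinylic sulfonyl group and reduces the ketone, and the route is rejoined at 23.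

2. Step 5. Addition at the β-carbon flanked by the quaternary C4 may be slow, may compete with 1,2-addition, or may show low or opposite facial discrimination. Fallback: setting out from 9, CuBr·SMe2-catalysed conjugate addition of vinylmagnesium bromide with TESCl capture gives the racemic silyl enol ether F4. Simmons–Smith cyclopropanation gives the racemic vinyl bicyclohexane F5, and ozonolysis with NaBH4 work-up the racemic alcohol F6. Esterification with (S)-2-methoxy-2-phenylacetic acid (DCC, DMAP) and chromatographic separation of the diastereomers gives the ester F7, and LiOH hydrolysis returns to the route at 15.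

3. Step 8. Substitution at the β-branched primary carbon may be slow, so that the lithiated sulfone acts as a base (elimination) or the triflate decomposes. Fallback with reversed polarity at C6: setting out from 15, I2/PPh3/imidazole gives the iodide F8 and t-BuLi (Et2O, −78 °C) the alkyllithium F9. This adds to the (E)-enal F10 (from 3 with MnO2) to give the allylic alcohol F11. Mitsunobu displacement with thiophenol gives the allylic phenyl sulfide F12, and (NH4)6Mo7O24/H2O2 oxidises it to the sulfone, rejoining the route at 18.

Further compounds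
F1 | step 10 | ring-expanded β-chloro ketone, 3-chloro-3,5,5-trimethylcyclohexan-1-one carrying the sulfone chain at C4 (chloride epimers) | OCC[C@H](C)CC/C=C(\C)C(S(=O)(=O)c1ccccc1)C[C@H]1C(C)(C)CC(=O)CC1(C)Cl
F2 | step 10 | ring-expanded enone, 4-substituted 3,5,5-trimethylcyclohex-2-en-1-one | OCC[C@H](C)CC/C=C(\C)C(S(=O)(=O)c1ccccc1)C[C@H]1C(C)(C)CC(=O)C=C1C
F3 | step 10 | (13R)-15-hydroxy-7-(phenylsulfonyl)labd-7-en-2-one | OCC[C@H](C)CC[C@H]1C(C)=C(S(=O)(=O)c2ccccc2)C[C@H]2C(C)(C)CC(=O)C[C@]12C
F4 | step 5 | rac-triethyl[(2,4,4-trimethyl-3-vinylcyclopent-1-en-1-yl)oxy]silane | CC[Si](CC)(CC)OC1=C(C)C(C=C)C(C)(C)C1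
F5 | step 5 | rac-3,3,5-trimethyl-1-(triethylsilyloxy)-4-vinylbicyclo[3.1.0]hexane, cyclopropane anti to vinyl (one enantiomer drawn) | C=C[C@H]1C(C)(C)C[C@]2(O[Si](CC)(CC)CC)C[C@]12C
F6 | step 5 | racemate of 15 (relative configuration as in 15) | OCC1C(C)(C)CC2(O[Si](CC)(CC)CC)CC12C
F7 | step 5 | (S)-2-methoxy-2-phenylacetate of 15 | CO[C@H](C(=O)OC[C@H]1C(C)(C)C[C@]2(O[Si](CC)(CC)CC)C[C@]12C)c1ccccc1
F8 | step 8 | iodide corresponding to 15 | IC[C@H]1C(C)(C)C[C@]2(O[Si](CC)(CC)CC)C[C@]12C
F9 | step 8 | alkyllithium from F8 | [Li]C[C@H]1C(C)(C)C[C@]2(O[Si](CC)(CC)CC)C[C@]12C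
F10 | step 8 | (2E,6R)-8-(tert-butyldimethylsilyloxy)-2,6-dimethyloct-2-enal | CC(C)(C)[Si](C)(C)OCC[C@H](C)CC/C=C(\C)C=O
F11 | step 8 | C7 allylic alcohol (C7 epimers) | CC(C)(C)[Si](C)(C)OCC[C@H](C)CC/C=C(\C)C(O)C[C@H]1C(C)(C)C[C@]2(O[Si](CC)(CC)CC)C[C@]12C
F12 | step 8 | C7 allylic phenyl sulfide (C7 epimers) | CC(C)(C)[Si](C)(C)OCC[C@H](C)CC/C=C(\C)C(Sc1ccccc1)C[C@H]1C(C)(C)C[C@]2(O[Si](CC)(CC)CC)C[C@]12C
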